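Ring B is disconnected at C1'–C6' and C2'–C3': C1' and C2' are the alkyne carbons of 2-ethynyl-7,8-dimethoxychromone, C3'–C6' the four carbons of 3,4-dimethoxyfuran. One Diels–Alder addition with acid opening of the oxygen bridge builds the whole ring and turns the furan oxygen into the C3' hydroxyl beside the furan-derived methoxy carbons C4' and C5', so the lone phenol is told apart from the methyl ethers without protection. The precursor is a flat, achiral chromone (rings A and C finished) carrying only an ethynyl group on C2; the symmetric furan leaves no regiochemical choice in the cycloaddition. C2 is set last by asymmetric conjugate reduction.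

Key step: step 5

Assumption: 3,4-dimethoxyfuran is taken as a purchasable building block.
Assumption: (S)-DTBM-SEGPHOS is written in step 6 as the ligand hand expected to deliver hydride to the C2 face that leads to (S); the sense of induction is to be confirmed on the first run and the (R)-ligand used if it proves to be the reverse.

Step 1
Reactants: 1 2'-hydroxy-3',4'-dimethoxyacetophenone; 2 diethyl oxalate
Product: 4 ethyl 7,8-dimethoxy-4-oxo-4H-chromene-2-carboxylate, via diketo ester 3 (not isolated)
Conditions: NaOEt (3 equiv), EtOH, reflux; then conc. HCl, EtOH, reflux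
Reagents that add atoms: none
Why: Crossed Claisen condensation of the methyl ketone enolate with the non-enolisable oxalate gives the 2,4-dioxo ester 3, whose phenol closes onto the C2 ketone with loss of water under acid (classical chromone-2-carboxylate synthesis).

Step 2
Reactants: 4 ethyl 7,8-dimethoxy-4-oxo-4H-chromene-2-carboxylate
Product: 5 2-(hydroxymethyl)-7,8-dimethoxy-4H-chromen-4-one
Conditions: NaBH4 (1.5 equiv), MeOH, 0 °C
Reagents that add atoms: none
Why: Chemoselective borohydride reduction: the ester on the oxygen-bearing C2 is activated like an α-alkoxyacrylate and should be reduced at 0 °C, while the pyrone carbonyl, a vinylogous ester, is left alone.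

Step 3
Reactants: 5 2-(hydroxymethyl)-7,8-dimethoxy-4H-chromen-4-one
Product: 6 7,8-dimethoxy-4-oxo-4H-chromene-2-carbaldehyde
Conditions: Dess–Martin periodinane (1.2 equiv), CH2Cl2, 0 °C to rt
Reagents that add atoms: none
Why: Dess–Martin oxidation of the primary allylic-type alcohol stops at the aldehyde under neutral, anhydrous conditions that spare the pyrone and the aryl ethers; the electrophilic aldehyde is used crude.

Step 4
Reactants: 6 7,8-dimethoxy-4-oxo-4H-chromene-2-carbaldehyde
Product: 7 2-ethynyl-7,8-dimethoxy-4H-chromen-4-one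
Conditions: dimethyl (1-diazo-2-oxopropyl)phosphonate (1.3 equiv), K2CO3 (2 equiv), MeOH, 0 °C to rt
Reagents that add atoms: dimethyl (1-diazo-2-oxopropyl)phosphonate, CC(=O)C(=[N+]=[N-])P(=O)(OC)OC
Why: Seyferth–Gilbert homologation in the Ohira–Bestmann variant: the diazomethylphosphonate anion freed by methanolysis adds to the aldehyde, and elimination of phosphate, loss of N2 and 1,2-hydride shift of the alkylidene carbene give the terminal alkyne under carbonate base mild enough for the pyrone at 0 °C.

Step 5
Reactants: 7 2-ethynyl-7,8-dimethoxy-4H-chromen-4-one; 8 3,4-dimethoxyfuran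
Product: 10 2-(3-hydroxy-4,5-dimethoxyphenyl)-7,8-dimethoxy-4H-chromen-4-one, via oxanorbornadiene 9 (not isolated)
Conditions: 8 (3 equiv), ZnI2 (1 equiv), CH2Cl2, 0 °C to rt; then camphorsulfonic acid (0.2 equiv), rt
Reagents that add atoms: none
Why: ZnI2 bound to the pyrone carbonyl lowers the LUMO of the enynone so that the electron-rich diene 8 adds through its two α-carbons across the alkyne in a normal-demand [4+2] cycloaddition, forming C1'–C6' and C2'–C3' and giving the 7-oxanorbornadiene 9; ring B is thus closed by an intermolecular cycloaddition that makes both bonds of the six-membered carbocycle in one event. Acid on the bridging oxygen then breaks C6'–O, because the resulting cyclohexadienyl cation carries its charge on C6', C2' and C4' (the last held by its methoxy group) and none on C1', which bears the electron-poor, zinc-bound chromonyl group; loss of the C3' proton aromatises the ring and leaves the former furan oxygen as the C3' phenol. The closest known reaction type is the Diels–Alder addition of furans to propiolates and ynones followed by acid or Lewis acid isomerisation of the oxanorbornadienes to meta-hydroxybenzoates. No stereocentre is created in 10, since the two bridgehead centres of racemic 9 are erased on aromatisation. The selectivities needed are alkyne over the pyrone C2=C3 bond as dienophile, secured by the unhindered terminal alkyne against a trisubstituted, oxygen-substituted alkene, and the direction of bridge opening, secured by the chromonyl group on C1' and the methoxy group on C4'; the symmetry of 8 removes any regiochemical question from the cycloaddition itself. The step is an addition followed by an isomerisation, so every atom of 7 and 8 should end in 10.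

Step 6
Reactants: 10 2-(3-hydroxy-4,5-dimethoxyphenyl)-7,8-dimethoxy-4H-chromen-4-one
Product: 12 (2S)-2-(3-hydroxy-4,5-dimethoxyphenyl)-7,8-dimethoxy-2,3-dihydro-4H-chromen-4-one, via bis-silyl enol ether 11 (not isolated)
Conditions: Cu(OAc)2 (5 mol %), (S)-DTBM-SEGPHOS (5.5 mol %), (EtO)2MeSiH (3.5 equiv), THF, 0 °C to rt; then 1 M HCl, THF, 0 °C
Reagents that add atoms: none
Why: Asymmetric CuH 1,4-reduction, known for 2-substituted chromones: the phenol is first silylated by the silane with loss of H2, the bisphosphine-bound CuH then delivers hydride to one face of C2 of the enone (ligand control, creating the (S) centre), and the silyl enol ether 11 is hydrolysed by cold dilute acid, conditions under which ring opening to the chalcone and hence racemisation should not occur.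

Compound list
1 | 2'-hydroxy-3',4'-dimethoxyacetophenone | CC(=O)c1ccc(OC)c(OC)c1O | starting material
2 | diethyl oxalate | CCOC(=O)C(=O)OCC | starting material
3 | ethyl 4-(2-hydroxy-3,4-dimethoxyphenyl)-2,4-dioxobutanoate | CCOC(=O)C(=O)CC(=O)c1ccc(OC)c(OC)c1O | intermediate
4 | ethyl 7,8-dimethoxy-4-oxo-4H-chromene-2-carboxylate | CCOC(=O)c1cc(=O)c2ccc(OC)c(OC)c2o1 | intermediate
5 | 2-(hydroxymethyl)-7,8-dimethoxy-4H-chromen-4-one | OCc1cc(=O)c2ccc(OC)c(OC)c2o1 | intermediate
6 | 7,8-dimethoxy-4-oxo-4H-chromene-2-carbaldehyde | O=Cc1cc(=O)c2ccc(OC)c(OC)c2o1 | intermediate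
7 | 2-ethynyl-7,8-dimethoxy-4H-chromen-4-one | C#Cc1cc(=O)c2ccc(OC)c(OC)c2o1 | intermediate
8 | 3,4-dimethoxyfuran | COc1cocc1OC | starting material
9 | 2-(5,6-dimethoxy-7-oxabicyclo[2.2.1]hepta-2,5-dien-2-yl)-7,8-dimethoxy-4H-chromen-4-one (racemic) | COC1=C(OC)C2OC1C=C2c1cc(=O)c2ccc(OC)c(OC)c2o1 | intermediate
10 | 2-(3-hydroxy-4,5-dimethoxyphenyl)-7,8-dimethoxy-4H-chromen-4-one | COc1cc(-c2cc(=O)c3ccc(OC)c(OC)c3o2)cc(O)c1OC | intermediate
11 | (2S)-4-[diethoxy(methyl)silyloxy]-2-{3-[diethoxy(methyl)silyloxy]-4,5-dimethoxyphenyl}-7,8-dimethoxy-2H-chromene | COc1cc([C@@H]2C=C(O[Si](C)(OCC)OCC)c3ccc(OC)c(OC)c3O2)cc(O[Si](C)(OCC)OCC)c1OC | intermediate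
12 | (2S)-2-(3-hydroxy-4,5-dimethoxyphenyl)-7,8-dimethoxy-2,3-dihydro-4H-chromen-4-one | COc1cc([C@@H]2CC(=O)c3ccc(OC)c(OC)c3O2)cc(O)c1OC | target

Total step count: 6. Longest linear sequence: 6 steps (1 to 12).

Steps most likely to fail

Step 5. The cycloaddition may be outrun by conjugate (Friedel–Crafts-type) addition of the furan to the activated alkyne or by acid-induced decomposition of the furan, and the bridge could open in the wrong direction. The fallback brings ring B in ready-made by the chalcone route, setting out from 1 and returning at 10. Claisen–Schmidt condensation of 1 with purchased 3-(benzyloxy)-4,5-dimethoxybenzaldehyde F1 (KOH, EtOH, rt) should give the chalcone (E)-3-[3-(benzyloxy)-4,5-dimethoxyphenyl]-1-(2-hydroxy-3,4-dimethoxyphenyl)prop-2-en-1-one F2. Oxidative cyclisation (catalytic I2, DMSO, 120 °C) should give the flavone benzyl ether 2-[3-(benzyloxy)-4,5-dimethoxyphenyl]-7,8-dimethoxy-4H-chromen-4-one F3. Hydrogenolysis (H2, Pd/C, EtOAc) then frees the phenol to give 10.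

Step 6. Hydride transfer to the electron-rich flavone may be slow, the facial selectivity may be insufficient, and C2 could be scrambled through ring opening during work-up. The fallback sets C2 by hydrogenation and restores the ketone by oxidation, setting out from 10 and returning at 12. Silylation (TBSCl, imidazole, DMF) should give the silyl ether 2-[3-(tert-butyldimethylsilyloxy)-4,5-dimethoxyphenyl]-7,8-dimethoxy-4H-chromen-4-one F4. Exhaustive asymmetric hydrogenation of the pyrone C=C and C=O (H2, Ru(cod)(2-methylallyl)2 with a chiral N-heterocyclic carbene ligand, KOt-Bu, toluene) should give the cis-flavanol (2S,4S)-2-[3-(tert-butyldimethylsilyloxy)-4,5-dimethoxyphenyl]-7,8-dimethoxychroman-4-ol F5; C2 is set by delivery of H2 to one face of the C2=C3 bond and the C4 configuration is immaterial. Oxidation of the benzylic alcohol (Dess–Martin periodinane, CH2Cl2) should give the flavanone silyl ether (2S)-2-[3-(tert-butyldimethylsilyloxy)-4,5-dimethoxyphenyl]-7,8-dimethoxychroman-4-one F6, and HF·pyridine (THF, 0 °C) removes the silyl group to give 12.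

Step 4. Methoxide may attack the pyrone ring, or methanol may add in conjugate fashion to the newly formed enynone. The fallback makes the C2–alkyne bond by conjugate alkynylation of a benzopyrylium ion instead of aldehyde homologation, setting out from 1 and returning at 7. Heating 1 with DMF dimethyl acetal (neat, 100 °C) should give the enaminone (E)-3-(dimethylamino)-1-(2-hydroxy-3,4-dimethoxyphenyl)prop-2-en-1-one F7, which closes with HCl in CH2Cl2 to 7,8-dimethoxy-4H-chromen-4-one F8. TBSOTf, then (triisopropylsilyl)acetylene, CuI and i-Pr2NEt (CH2Cl2, −78 °C to rt) should add the copper acetylide to C2 of the 4-silyloxybenzopyrylium ion and give the racemic silyl enol ether 4-(tert-butyldimethylsilyloxy)-7,8-dimethoxy-2-[(triisopropylsilyl)ethynyl]-2H-chromene F9. Saegusa–Ito oxidation (Pd(OAc)2, MeCN, rt) restores the pyrone as 7,8-dimethoxy-2-[(triisopropylsilyl)ethynyl]-4H-chromen-4-one F10, and fluoride buffered with acetic acid (TBAF, AcOH, THF, 0 °C) removes the silyl cap to give 7.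

Further compounds
F1 | step 5 | 3-(benzyloxy)-4,5-dimethoxybenzaldehyde (purchased) | COc1cc(C=O)cc(OCc2ccccc2)c1OC
F2 | step 5 | (E)-3-[3-(benzyloxy)-4,5-dimethoxyphenyl]-1-(2-hydroxy-3,4-dimethoxyphenyl)prop-2-en-1-one | COc1ccc(C(=O)/C=C/c2cc(OC)c(OC)c(OCc3ccccc3)c2)c(O)c1OC
F3 | step 5 | 2-[3-(benzyloxy)-4,5-dimethoxyphenyl]-7,8-dimethoxy-4H-chromen-4-one | COc1cc(-c2cc(=O)c3ccc(OC)c(OC)c3o2)cc(OCc2ccccc2)c1OC
F4 | step 6 | 2-[3-(tert-butyldimethylsilyloxy)-4,5-dimethoxyphenyl]-7,8-dimethoxy-4H-chromen-4-one | COc1cc(-c2cc(=O)c3ccc(OC)c(OC)c3o2)cc(O[Si](C)(C)C(C)(C)C)c1OC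
F5 | step 6 | (2S,4S)-2-[3-(tert-butyldimethylsilyloxy)-4,5-dimethoxyphenyl]-7,8-dimethoxychroman-4-ol | COc1cc([C@@H]2C[C@H](O)c3ccc(OC)c(OC)c3O2)cc(O[Si](C)(C)C(C)(C)C)c1OC
F6 | step 6 | (2S)-2-[3-(tert-butyldimethylsilyloxy)-4,5-dimethoxyphenyl]-7,8-dimethoxychroman-4-one | COc1cc([C@@H]2CC(=O)c3ccc(OC)c(OC)c3O2)cc(O[Si](C)(C)C(C)(C)C)c1OC
F7 | step 4 | (E)-3-(dimethylamino)-1-(2-hydroxy-3,4-dimethoxyphenyl)prop-2-en-1-one | CN(C)/C=C/C(=O)c1ccc(OC)c(OC)c1O
F8 | step 4 | 7,8-dimethoxy-4H-chromen-4-one | O=c1ccoc2c(OC)c(OC)ccc12
F9 | step 4 | 4-(tert-butyldimethylsilyloxy)-7,8-dimethoxy-2-[(triisopropylsilyl)ethynyl]-2H-chromene (racemic) | COc1ccc2c(c1OC)OC(C#C[Si](C(C)C)(C(C)C)C(C)C)C=C2O[Si](C)(C)C(C)(C)C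
F10 | step 4 | 7,8-dimethoxy-2-[(triisopropylsilyl)ethynyl]-4H-chromen-4-one | COc1ccc2c(=O)cc(C#C[Si](C(C)C)(C(C)C)C(C)C)oc2c1OC
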